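**Retrosynthetic overview**

- The target is cut at the ester C–O bond into 4-hydroxy-3-(2-methylbut-3-en-2-yl)-6-phenyl-2-pyrone and 3-hydroxy-3-methylbutanoic acid; the pyronol is unmasked from its 4-ethyl ether.
- The 4-ethoxypyrone is cut at pyrone C3–C4 and C5–C6 ([4+2] cycloaddition, then loss of N2) into 5-(2-methylbut-3-en-2-yl)-2-phenyl-1,3,4-oxadiazin-6-one and ethoxyacetylene.
- The oxadiazinone comes from carbodiimide ring closure of the N-benzoylhydrazone of 3,3-dimethyl-2-oxopent-4-enoic acid; the keto acid comes from diethyl oxalate and a prenyl Grignard reagent reacting at its tertiary terminus.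
- Feature on which the strategy rests: in the 2-pyrone ring, O1–C2(=O), C3 (quaternary 1,1-dimethylallyl carbon attached) and C6 (phenyl) map onto O1–C6(=O), C5 and C2 of the oxadiazinone, and C4(–O)/C5(–H) map onto a terminal ynol ether. The quaternary carbon is therefore in place before the pyrone exists.
- Ring order: the phenyl ring is purchased; the oxadiazinone ring is closed first (step 4) and is then converted into the pyrone ring (step 5).

Key step: step 5

Assumption: the target is achiral, so no stereocentre has to be set; the hydrazone geometry drawn for the acylhydrazone is the expected one, and the other isomer should equilibrate to it under the acidic condensation conditions.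

**Route**

Step 1
Reactants: 1 prenyl chloride (1-chloro-3-methylbut-2-ene); 2 diethyl oxalate
Product: 4 ethyl 3,3-dimethyl-2-oxopent-4-enoate, via prenylmagnesium chloride 3 (not isolated)
Conditions: Mg turnings (excess), THF, 0 °C, slow addition of 1; then cannulation into 2 (2 equiv), THF, −78 °C; cold 1 M HCl quench
Reagents that add atoms: none
Why: Mono-acylation of a Grignard reagent by a dialkyl oxalate, in which the prenyl reagent reacts with allylic transposition (SE2', six-membered transition state) so that its tertiary carbon bonds to the carbonyl, while inverse addition at −78 °C keeps the magnesium hemiketal alkoxide intact until the quench and stops the reaction at the α-keto ester.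

Step 2
Reactants: 4 ethyl 3,3-dimethyl-2-oxopent-4-enoate
Product: 5 3,3-dimethyl-2-oxopent-4-enoic acid
Conditions: LiOH·H2O, THF/H2O, 0 °C; then 1 M HCl to pH 2, extraction
Reagents that add atoms: lithium hydroxide, [Li+].[OH-] (supplies the carboxyl oxygen)
Why: Ester saponification (BAc2) is fast for an α-keto ester at 0 °C, and the quaternary α-carbon carries no hydrogen, so neither aldol chemistry nor migration of the vinyl double bond can interfere.

Step 3
Reactants: 5 3,3-dimethyl-2-oxopent-4-enoic acid; 6 benzhydrazide
Product: 7 (2Z)-2-(2-benzoylhydrazinylidene)-3,3-dimethylpent-4-enoic acid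
Conditions: EtOH, 25 → 50 °C; the product is collected by crystallisation
Reagents that add atoms: none
Why: Acylhydrazone condensation, which tert-alkyl α-keto acids undergo readily under their own acid catalysis; the benzamido group should settle syn to the carboxyl group (away from the tert-alkyl group and hydrogen-bonded to the acid), which is the geometry needed for ring closure.

Step 4
Reactants: 7 (2Z)-2-(2-benzoylhydrazinylidene)-3,3-dimethylpent-4-enoic acid
Product: 8 5-(2-methylbut-3-en-2-yl)-2-phenyl-6H-1,3,4-oxadiazin-6-one
Conditions: N,N'-dicyclohexylcarbodiimide (DCC, 1.05 equiv), dry THF, 0 °C → rt; filtration of the urea under argon, concentration; used promptly with exclusion of moisture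
Reagents that add atoms: none
Why: Carbodiimide cyclodehydration of an α-keto acid N-acylhydrazone, the standard entry to 1,3,4-oxadiazin-6-ones, in which the benzamide oxygen attacks the O-acylisourea-activated carboxyl group in a six-membered intramolecular O-acylation.

Step 5
Reactants: 8 5-(2-methylbut-3-en-2-yl)-2-phenyl-6H-1,3,4-oxadiazin-6-one; 9 ethoxyacetylene
Product: 11 4-ethoxy-3-(2-methylbut-3-en-2-yl)-6-phenyl-2H-pyran-2-one, via bicyclic azo adduct 10 (not isolated)
Conditions: 9 (3–5 equiv, solution in hexanes), dry toluene, argon, sealed tube, 25 → 60 °C (kept below 80 °C), until N2 evolution ends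
Reagents that add atoms: none
Why: The C2=N3–N4=C5 diazadiene of 8 is electron-poor and the ynol ether electron-rich, so an inverse-electron-demand, probably asynchronous [4+2] is expected in which the nucleophilic CH terminus of 9 bonds first to the phenyl-bearing C2, the only attack that places the negative charge on N3 in conjugation through N4=C5 with the lactone carbonyl, after which the aza-enolate carbon C5 closes onto the ethoxy-stabilised cationic carbon. The bicyclo[2.2.2] azo adduct 10 then loses N2 irreversibly by retro-[4+2], and the O1–C6(=O) unit of 8 survives as O1–C2(=O) of the pyrone. The closest known reaction type is the cycloaddition/nitrogen-extrusion of 1,3,4-oxadiazin-6-ones with alkynes to 2-pyrones, the oxadiazinone counterpart of the tetrazine and triazine Diels–Alder/retro-Diels–Alder sequences. The pyrone ring is closed by intermolecular [4+2] cycloaddition across C2 and C5 of the diazadiene (forming pyrone C5–C6 and C3–C4) followed by cycloreversion, and no stereocentre remains because both bridgeheads of 10 become sp2 carbons. The selectivity required is regiochemical (ethoxy at C4, hydrogen at C5); it is secured by the electronic match just described and reinforced sterically, since the unsubstituted alkyne carbon makes the first bond at the less hindered phenyl-bearing carbon and the carbon next to the quaternary centre is engaged last and intramolecularly. Keeping the temperature low prevents fragmentation of 9 to ketene and ethylene, and the isolated vinyl group of 8 cannot compete with the ynol ether used in excess.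

Step 6
Reactants: 11 4-ethoxy-3-(2-methylbut-3-en-2-yl)-6-phenyl-2H-pyran-2-one
Product: 12 4-hydroxy-3-(2-methylbut-3-en-2-yl)-6-phenyl-2H-pyran-2-one
Conditions: NaSEt (3 equiv), degassed DMF, 90 °C; then cold 1 M HCl, extraction
Reagents that add atoms: none
Why: Nucleophilic O-dealkylation (SN2 at the ethyl CH2 by a soft thiolate) should be feasible because the 4-alkoxy-2-pyrone is a vinylogous ester whose pyronolate leaving group corresponds to an acid of pKa about 5; attack at ring C4 is screened by the adjacent quaternary carbon, and the basic medium holds the product as its unreactive anion and avoids acid-induced cyclisation of the hydroxyl onto the vinyl group.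

Step 7
Reactants: 12 4-hydroxy-3-(2-methylbut-3-en-2-yl)-6-phenyl-2H-pyran-2-one; 13 3-hydroxy-3-methylbutanoic acid
Product: 14 3-(2-methylbut-3-en-2-yl)-2-oxo-6-phenyl-2H-pyran-4-yl 3-hydroxy-3-methylbutanoate (target)
Conditions: N,N'-dicyclohexylcarbodiimide (DCC, 1.2 equiv), 4-(dimethylamino)pyridine (DMAP, 0.1 equiv), CH2Cl2, 0 °C → rt; filtration, non-basic work-up, rapid chromatography
Reagents that add atoms: none
Why: Steglich esterification, in which the acidic pyronol intercepts the acylpyridinium ion much faster than the hindered tertiary hydroxyl of the acid, and the substituted C3 position rules out the usual DMAP-promoted O-to-C acyl shift of 4-acyloxypyrones.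

**Compound list**

1 | prenyl chloride (1-chloro-3-methylbut-2-ene) | CC(C)=CCCl | starting material
2 | diethyl oxalate | CCOC(=O)C(=O)OCC | starting material
3 | prenylmagnesium chloride | CC(C)=CC[Mg]Cl | intermediate (not isolated)
4 | ethyl 3,3-dimethyl-2-oxopent-4-enoate | C=CC(C)(C)C(=O)C(=O)OCC | intermediate
5 | 3,3-dimethyl-2-oxopent-4-enoic acid | C=CC(C)(C)C(=O)C(=O)O | intermediate
6 | benzhydrazide | NNC(=O)c1ccccc1 | starting material
7 | (2Z)-2-(2-benzoylhydrazinylidene)-3,3-dimethylpent-4-enoic acid | OC(=O)/C(=N\NC(=O)c1ccccc1)C(C)(C)C=C | intermediate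
8 | 5-(2-methylbut-3-en-2-yl)-2-phenyl-6H-1,3,4-oxadiazin-6-one | O=C1OC(c2ccccc2)=NN=C1C(C)(C)C=C | intermediate
9 | ethoxyacetylene | C#COCC | starting material
10 | 8-ethoxy-4-(2-methylbut-3-en-2-yl)-1-phenyl-2-oxa-5,6-diazabicyclo[2.2.2]octa-5,7-dien-3-one (racemic, transient; relative configuration of the bridgeheads fixed by the bicycle) | O=C1OC2(c3ccccc3)N=NC1(C(C)(C)C=C)C(OCC)=C2 | intermediate (not isolated)
11 | 4-ethoxy-3-(2-methylbut-3-en-2-yl)-6-phenyl-2H-pyran-2-one | C=CC(C)(C)c1c(OCC)cc(-c2ccccc2)oc1=O | intermediate
12 | 4-hydroxy-3-(2-methylbut-3-en-2-yl)-6-phenyl-2H-pyran-2-one | C=CC(C)(C)c1c(O)cc(-c2ccccc2)oc1=O | intermediate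
13 | 3-hydroxy-3-methylbutanoic acid | CC(C)(O)CC(=O)O | starting material
14 | 3-(2-methylbut-3-en-2-yl)-2-oxo-6-phenyl-2H-pyran-4-yl 3-hydroxy-3-methylbutanoate | C=CC(C)(C)c1c(OC(=O)CC(C)(C)O)cc(-c2ccccc2)oc1=O | target

**Step count**

Total step count: 7. Longest linear sequence: 7 steps (steps 1 to 7, from 1 and 2 to 14).

**Steps most likely to fail**

1. Step 5 (key step). What may go wrong: the first bond may form but closure onto the carbon next to the quaternary centre may stall, so that the zwitterion opens the lactone or oligomerises the ynol ether; the regiochemistry may invert; or the ynol ether may fragment to ketene before it is consumed. Fallback, a change of ring construction: it sets out from prenyl chloride 1 and returns at 12. Commercial 4-hydroxy-6-phenyl-2H-pyran-2-one F1 would be O-alkylated with 1 (K2CO3, acetone, reflux, separation from C-alkylated material) to give 4-[(3-methylbut-2-en-1-yl)oxy]-6-phenyl-2H-pyran-2-one F2. Heating F2 in toluene at reflux should bring about the [3,3] Claisen rearrangement, which can only deliver the allyl unit, inverted, to C3, and after enolisation gives 12. The heating would be stopped at full conversion to limit cyclisation of the hydroxyl onto the new vinyl group. This bypasses steps 1 to 6.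

2. Step 6. What may go wrong: the thiolate may add to the ring at C4 or C6 (addition–elimination or lactone opening) faster than it displaces at the ethyl carbon, which is a slow SN2 centre. Fallback, a change of the oxygen substituent so that the unmasking is an acid-induced loss of an alkene and not a displacement: it sets out from 8 and returns at 12. The oxadiazinone 8 would be combined with tert-butoxyacetylene F3 at 20–35 °C (below the temperature at which this ynol ether gives ketene) to form the bicyclic azo adduct 8-tert-butoxy-4-(2-methylbut-3-en-2-yl)-1-phenyl-2-oxa-5,6-diazabicyclo[2.2.2]octa-5,7-dien-3-one F4, which should lose N2 to give 4-tert-butoxy-3-(2-methylbut-3-en-2-yl)-6-phenyl-2H-pyran-2-one F5. Brief treatment of F5 with trifluoroacetic acid in CH2Cl2 at 0 °C should expel 2-methylpropene and give 12.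

3. Step 7. What may go wrong: the activated acid may be consumed through its own tertiary hydroxyl (β-lactone or oligoester formation) or by dehydration to the unsaturated acyl unit, while acyl transfer to the hindered, weakly nucleophilic pyronol oxygen is slow; the activated ester product may also be lost on work-up. Fallback, protection of the hydroxyl and a more reactive acyl donor: it sets out from 13 and 12 and returns at 14. Acid 13 would be silylated twice (Et3SiCl, imidazole, DMF) to triethylsilyl 3-methyl-3-[(triethylsilyl)oxy]butanoate F6, whose silyl ester would be cleaved selectively (K2CO3, aqueous THF) to 3-methyl-3-[(triethylsilyl)oxy]butanoic acid F7. 1-Chloro-N,N,2-trimethylprop-1-en-1-amine in CH2Cl2 at 0 °C would convert F7 under neutral conditions into 3-methyl-3-[(triethylsilyl)oxy]butanoyl chloride F8. Addition of F8 to the sodium salt of 12 (NaH, THF, 0 °C) should give 3-(2-methylbut-3-en-2-yl)-2-oxo-6-phenyl-2H-pyran-4-yl 3-methyl-3-[(triethylsilyl)oxy]butanoate F9, and HF·pyridine in THF at 0 °C should remove the silyl group to give 14.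

**Further compounds**

F1 | step 5 | 4-hydroxy-6-phenyl-2H-pyran-2-one | O=c1cc(O)cc(-c2ccccc2)o1
F2 | step 5 | 4-[(3-methylbut-2-en-1-yl)oxy]-6-phenyl-2H-pyran-2-one | CC(C)=CCOc1cc(-c2ccccc2)oc(=O)c1
F3 | step 6 | tert-butoxyacetylene | CC(C)(C)OC#C
F4 | step 6 | 8-tert-butoxy-4-(2-methylbut-3-en-2-yl)-1-phenyl-2-oxa-5,6-diazabicyclo[2.2.2]octa-5,7-dien-3-one (racemic, not isolated) | O=C1OC2(c3ccccc3)N=NC1(C(C)(C)C=C)C(OC(C)(C)C)=C2
F5 | step 6 | 4-tert-butoxy-3-(2-methylbut-3-en-2-yl)-6-phenyl-2H-pyran-2-one | C=CC(C)(C)c1c(OC(C)(C)C)cc(-c2ccccc2)oc1=O
F6 | step 7 | triethylsilyl 3-methyl-3-[(triethylsilyl)oxy]butanoate (not isolated) | CC[Si](CC)(CC)OC(C)(C)CC(=O)O[Si](CC)(CC)CC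
F7 | step 7 | 3-methyl-3-[(triethylsilyl)oxy]butanoic acid | CC[Si](CC)(CC)OC(C)(C)CC(=O)O
F8 | step 7 | 3-methyl-3-[(triethylsilyl)oxy]butanoyl chloride (not isolated) | CC[Si](CC)(CC)OC(C)(C)CC(=O)Cl
F9 | step 7 | 3-(2-methylbut-3-en-2-yl)-2-oxo-6-phenyl-2H-pyran-4-yl 3-methyl-3-[(triethylsilyl)oxy]butanoate | C=CC(C)(C)c1c(OC(=O)CC(C)(C)O[Si](CC)(CC)CC)cc(-c2ccccc2)oc1=O
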